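Remark on the chemistry: the single stereocentre of the given SMILES works out as R (O > C6' > C4' > H). The ring is numbered C1 (OH flanked by side chain and methyl), C2 (side chain), C4 (OH), C6 (CH3); the side chain is numbered C1' to C16' starting at the ring.

## Analysis of the target

The target is an open-chain meroterpenoid: a 2-methylhydroquinone whose ring carbon C2 carries a C20 tetraprenyl chain. The chain holds three (E)-trisubstituted olefins (C2'=C3', C6'=C7', C10'=C11') and a terminal isopropylidene (C14'=C15'). The only stereocentre is C5' (R), a secondary alcohol that is allylic to C6'=C7' and homoallylic to C2'=C3'. Because it stands alone, there is nothing to relay from: it must be set absolutely, in the middle of a flexible chain, between a CH2 and a vinyl CH that offer a reagent little to grip. The sensitive groups are the hydroquinone (air oxidation), the ortho-allyl phenol (acid closes a chroman onto C3'), the C5' allylic alcohol (ionisation, transposition, dehydration) and the skipped polyene (cationic cyclisation). The segment C2'=C3'(CH3)–C4'H2–C5'H(OH)–C6'H=C7' is a 1,5-dien-3-ol, the exact retron of a [2,3]-Wittig rearrangement of a bis-allylic ether. Cutting C4'–C5' and tying O to C2' splits the chain into a purchasable C15 farnesyl unit and an aryl-C5 unit. It also moves the stereochemical problem to C2', where a Sharpless epoxidation can solve it. The hard points are therefore the C5' configuration, the E geometry of the two olefins beside it, the ring regiochemistry (chain ortho to the C1 oxygen, meta to the methyl) and an end game free of acid.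

## Retrosynthetic reasoning

16 ⇒ 14 (two O–CH3 bonds on the ring). The free hydroquinone is unmasked last because 16 tolerates neither air nor acid. The mask is the dimethyl ether 14, which survives organomagnesium chemistry, zinc and alkyllithium base. It is removed without strong acid by oxidative demethylation to quinone 15 and mild reduction. The forward step must oxidise the arene faster than the allylic alcohol.

14 ⇒ 12 (cut C4'–C5', reconnect O to C2'; the key disconnection). The 1,5-dien-3-ol of 14 is read as the product of a [2,3]-Wittig rearrangement of the (S)-configured farnesyl ether 12, through the lithiated ether 13. One operation has to form the C4'–C5' bond that joins the C15 and aryl-C5 halves, create C5' with R configuration by 1,3-transfer of chirality from C2', set C2'=C3' as E, and release the allylic alcohol. Cutting here is preferred because both partners of 12 are simple and because a stereocentre at C2' is easy to set. In the envelope transition state, CH2Ar on C2' sits outside and the alkenyl group on C5' sits exo; with this arrangement (S)-C2' maps onto (R)-C5'.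

12 ⇒ 9 + 10 (O–C5' bond). Ether 12 comes from the (S)-allylic alcohol 9 and (2E,6E)-farnesyl bromide 10 by Williamson etherification through alkoxide 11. The C2'–O bond is not touched, so the configuration of 9 is carried into 12. The whole C5'–C16' segment with its two E-olefins is bought.

9 ⇒ 8 ⇒ 7 (oxygen stays on C2', the olefin moves to C3'=C4'). The isopropenyl carbinol 9 is the reductive ring-opening product of epoxy iodide 8, which comes from epoxy alcohol 7. The C2'–O bond of 9 is the C3–O bond of the epoxide, so (3S) in 7 becomes (S) in 9 without any bond to the stereocentre being broken.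

7 ⇒ 6 (epoxide C–O bonds). A Sharpless asymmetric epoxidation of the (E)-trisubstituted allylic alcohol 6 sets the stereocentre. This substrate class gives high enantioselectivity, and the catalyst enantiomer is chosen to give (2S,3S).

6 ⇒ 3 + 4 (ring C2–C1' bond). The aryl bromide 3 is turned into the arylmagnesium bromide 5, which opens racemic 2-methyl-2-vinyloxirane 4 in a copper-catalysed SN2' reaction. One step attaches all five carbons C1'–C4' plus the methyl with the E-olefin and the hydroxyl handle. The ring regiochemistry is fixed by the position of the bromine.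

3 ⇒ 2 ⇒ 1 (C–Br and O–CH3 bonds). Bromination of 4-methoxy-2-methylphenol 1 can only go ortho to the free hydroxyl, since the other ortho position and the para position are blocked. O-Methylation of 2 gives 3.

## Alternatives that were turned down

Alternative 1: the textbook cut at C5'–C6', a secondary allylic alcohol from an aldehyde and an alkenyl metal. The forward key step would be a catalytic asymmetric Nozaki–Hiyama–Kishi or alkenylzinc addition of vinyl iodide A2 to aldehyde A1.
- A1 is a β,γ-unsaturated aldehyde whose C4' methylene lies between C=O and C3'=C2'. It enolises easily, drifts into conjugation and loses the 2'E geometry.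
- The stereocentre would rest on catalyst control at an unbranched α-CH2 aldehyde, the weakest case for such additions.
- A2 needs its own stereodefined synthesis (carbometalation of a C13 terminal alkyne), whereas the chosen route buys the C15 unit as 10.
- Two fragments of four to five steps each stand against one. The sister cut at C4'–C5' by carbonyl addition is kept only as the fallback for step 8.

Alternative 2: cut the ring C2–C1' bond last. The forward key step would be a copper-mediated allylic substitution of the fully built C20 allylic bromide A3 by the arylmagnesium bromide 5.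
- This is the usual way to prenylated hydroquinones and is convergent on paper, but it only relocates the problem: A3 still contains C5' and both flanking E-olefins.
- A3 must also be differentiated at both ends (bromide at C1', protected alcohol at C5'). That costs a protecting group and at least eight steps.
- The aryl copper species can attack A3 in SN2' fashion at C3'.

Alternative 3: form the C5'–O bond last, copying the presumed biosynthesis. The hydroquinone would be alkylated with the intact C20 chain to give the 5'-deoxy compound A4, followed by allylic oxidation at C5'.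
- C5' is one of seven allylic methylenes (C1', C4', C5', C8', C9', C12', C13') beside five allylic methyl groups.
- Ene-type oxidants would favour the terminal (E)-methyl on C15' or give transposed products.
- No reagent distinguishes the two enantiotopic hydrogens on C5'.
- The electron-rich hydroquinone would be oxidised before any C–H bond. The step count is low, but the key step cannot be defended.

Key step: step 8

## Route

Step 1
Reactants: 1 4-methoxy-2-methylphenol
Product: 2 2-bromo-4-methoxy-6-methylphenol
Conditions: Br2 (1.0 equiv), CH2Cl2, 0 °C
Reagents that add atoms: bromine, BrBr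
Why: Electrophilic aromatic bromination; the free hydroxyl is the strongest director and its para position (OCH3) and one ortho position (CH3) are blocked, so bromine should enter the remaining ortho carbon.

Step 2
Reactants: 2 2-bromo-4-methoxy-6-methylphenol
Product: 3 1-bromo-2,5-dimethoxy-3-methylbenzene
Conditions: MeI, K2CO3, acetone, 56 °C
Reagents that add atoms: iodomethane, CI
Why: Williamson O-methylation of the phenol; the two methyl ethers mask the hydroquinone through the organometallic and strongly basic steps.

Step 3
Reactants: 3 1-bromo-2,5-dimethoxy-3-methylbenzene; 4 2-methyl-2-vinyloxirane (racemic)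
Product: 6 (2E)-4-(2,5-dimethoxy-3-methylphenyl)-2-methylbut-2-en-1-ol, via arylmagnesium bromide 5 (not isolated)
Conditions: Mg turnings, THF, 50 °C; then CuI (10 mol %), 4 (1.5 equiv), THF, −30 °C to 0 °C; aq. NH4Cl
Reagents that add atoms: none
Why: Magnesium insertion gives 5; copper-catalysed SN2' opening of the vinyl oxirane delivers the aryl group to the terminal vinyl carbon, a reaction type that gives mainly the (E)-2-methylalk-2-en-1-ol. The stereocentre of racemic 4 is destroyed, so its configuration does not matter; any Z isomer is to be removed by chromatography before step 4.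

Step 4
Reactants: 6 (2E)-4-(2,5-dimethoxy-3-methylphenyl)-2-methylbut-2-en-1-ol
Product: 7 [(2S,3S)-3-(2,5-dimethoxy-3-methylbenzyl)-2-methyloxiran-2-yl]methanol
Conditions: Ti(OiPr)4 (10 mol %), L-(+)-diethyl tartrate (12 mol %), t-BuOOH (2 equiv, in decane), 4 Å MS, CH2Cl2, −20 °C
Reagents that add atoms: tert-butyl hydroperoxide, CC(C)(C)OO
Why: Sharpless asymmetric epoxidation; with the L-(+)-tartrate catalyst an (E)-allylic alcohol of this pattern is epoxidised on the face that gives the (2S,3S)-epoxy alcohol, the same sense as for (E)-hex-2-en-1-ol. Trisubstituted (E)-allylic alcohols are among the best substrates; C3 of 7 is the future C2'.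

Step 5
Reactants: 7 [(2S,3S)-3-(2,5-dimethoxy-3-methylbenzyl)-2-methyloxiran-2-yl]methanol
Product: 8 (2R,3S)-3-(2,5-dimethoxy-3-methylbenzyl)-2-(iodomethyl)-2-methyloxirane
Conditions: I2, PPh3, imidazole, Et2O/MeCN 3:1, 0 °C
Reagents that add atoms: iodine, [I][I]
Why: Appel-type iodination (phosphonium activation, SN2 by iodide at the primary carbon); neither epoxide carbon is touched, and the descriptor at C2 changes from S to R only because CH2I outranks the ring carbon.

Step 6
Reactants: 8 (2R,3S)-3-(2,5-dimethoxy-3-methylbenzyl)-2-(iodomethyl)-2-methyloxirane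
Product: 9 (2S)-1-(2,5-dimethoxy-3-methylphenyl)-3-methylbut-3-en-2-ol
Conditions: Zn dust, AcOH (2 equiv), EtOH, 25 °C
Reagents that add atoms: none
Why: Zinc inserts into the C–I bond and the β-alkoxy organozinc fragments with opening of the epoxide (reductive elimination), which leaves the oxygen on C2' as a free alcohol and unveils the isopropenyl group. The C2'–O bond is never broken, so 3S in 8 becomes S in 9.

Step 7
Reactants: 9 (2S)-1-(2,5-dimethoxy-3-methylphenyl)-3-methylbut-3-en-2-ol; 10 (2E,6E)-1-bromo-3,7,11-trimethyldodeca-2,6,10-triene (farnesyl bromide)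
Product: 12 1-[(2S)-3-methyl-2-{[(2E,6E)-3,7,11-trimethyldodeca-2,6,10-trien-1-yl]oxy}but-3-en-1-yl]-2,5-dimethoxy-3-methylbenzene, via sodium alkoxide 11 (not isolated)
Conditions: NaH (1.3 equiv), THF/DMF 4:1, 0 °C; then 10 (1.2 equiv), n-Bu4NI (5 mol %), 0 °C to 25 °C
Reagents that add atoms: none
Why: Williamson ether synthesis, SN2 of alkoxide 11 on the primary allylic bromide; the C2'–O bond is untouched (S retained) and the 2E,6E geometry of the farnesyl unit is carried over.

Step 8
Reactants: 12 1-[(2S)-3-methyl-2-{[(2E,6E)-3,7,11-trimethyldodeca-2,6,10-trien-1-yl]oxy}but-3-en-1-yl]-2,5-dimethoxy-3-methylbenzene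
Product: 14 (2E,5R,6E,10E)-1-(2,5-dimethoxy-3-methylphenyl)-3,7,11,15-tetramethylhexadeca-2,6,10,14-tetraen-5-ol, via lithiated ether 13 (not isolated)
Conditions: n-BuLi (2.0 equiv), THF, −78 °C to −40 °C; then H2O
Reagents that add atoms: none
Why: n-BuLi should remove a proton from C5', the only α-oxy allylic CH2 (the other α-oxy hydrogen, on C2', is tertiary, and unsymmetrical bis-allylic ethers are known to be lithiated at the less substituted α-carbon), to give the α-oxyallyllithium 13. 13 then undergoes the concerted, suprafacial [2,3]-Wittig rearrangement through a five-membered envelope transition state in which C5' bonds to C4' while O–C2' breaks and the double bond moves to C2'=C3'; the closest known reaction type is the [2,3]-Wittig rearrangement of unsymmetrical bis-allylic ethers to 1,5-dien-3-ols, including ethers of enantioenriched 2-methylalk-1-en-3-ols. No ring is closed: the five-membered array exists only in the transition state. The new stereocentre C5' is controlled by the stereocentre at C2', which is consumed: CH2Ar on C2' takes the pseudo-equatorial (outside) position, which fixes the face of the C3'=C4' terminus that is attacked and makes C2'=C3' E (CH2Ar cis to the C3' methyl), and the alkenyl group on C5' takes the exo position, away from C3' and its methyl group; for the (S)-ether this combination maps onto (R)-C5'. The step needs four selectivities: α'- over α-lithiation (CH2 against tertiary CH), [2,3] over [1,2] and [1,4] shifts (low temperature, and the fully substituted C7' blocks reaction through the γ-carbon of the anion), E over Z at C2'=C3' and exo over endo at C5' (both set by the C2' substituent and the C3' methyl group). The 6'E geometry should survive because 13 rearranges at −78 °C faster than the allyl anion rotates, and the lithium alkoxide formed does not undergo oxy-Cope rearrangement at this temperature.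

Step 9
Reactants: 14 (2E,5R,6E,10E)-1-(2,5-dimethoxy-3-methylphenyl)-3,7,11,15-tetramethylhexadeca-2,6,10,14-tetraen-5-ol
Product: 16 2-[(2E,5R,6E,10E)-5-hydroxy-3,7,11,15-tetramethylhexadeca-2,6,10,14-tetraen-1-yl]-6-methylbenzene-1,4-diol, via quinone 15 (not isolated)
Conditions: (NH4)2Ce(NO3)6 (2.5 equiv), MeCN/H2O 2:1, 0 °C, 15 min; Et2O extraction; then aq. Na2S2O4, Et2O, 25 °C, under Ar
Reagents that add atoms: water, O
Why: Oxidative demethylation of the 1,4-dimethoxyarene by the tetravalent cerium salt (two one-electron oxidations, ipso attack of water, loss of two methanol) should give quinone 15 much faster than the allylic alcohol or the olefins react. Dithionite then reduces the quinone to the hydroquinone under near-neutral conditions, which spares the ortho-allyl phenol and C5'.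

## Compound list

1 | 4-methoxy-2-methylphenol | COc1ccc(O)c(C)c1 | starting material
2 | 2-bromo-4-methoxy-6-methylphenol | COc1cc(C)c(O)c(Br)c1 | intermediate
3 | 1-bromo-2,5-dimethoxy-3-methylbenzene | COc1cc(C)c(OC)c(Br)c1 | intermediate
4 | 2-methyl-2-vinyloxirane (racemic) | C=CC1(C)CO1 | starting material
5 | (2,5-dimethoxy-3-methylphenyl)magnesium bromide | COc1cc(C)c(OC)c([Mg]Br)c1 | intermediate
6 | (2E)-4-(2,5-dimethoxy-3-methylphenyl)-2-methylbut-2-en-1-ol | OC/C(C)=C/Cc1cc(OC)cc(C)c1OC | intermediate
7 | [(2S,3S)-3-(2,5-dimethoxy-3-methylbenzyl)-2-methyloxiran-2-yl]methanol | OC[C@]1(C)O[C@H]1Cc2cc(OC)cc(C)c2OC | intermediate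
8 | (2R,3S)-3-(2,5-dimethoxy-3-methylbenzyl)-2-(iodomethyl)-2-methyloxirane | IC[C@]1(C)O[C@H]1Cc2cc(OC)cc(C)c2OC | intermediate
9 | (2S)-1-(2,5-dimethoxy-3-methylphenyl)-3-methylbut-3-en-2-ol | C=C(C)[C@@H](O)Cc1cc(OC)cc(C)c1OC | intermediate
10 | (2E,6E)-1-bromo-3,7,11-trimethyldodeca-2,6,10-triene (farnesyl bromide) | CC(C)=CCC/C(C)=C/CC/C(C)=C/CBr | starting material
11 | sodium (2S)-1-(2,5-dimethoxy-3-methylphenyl)-3-methylbut-3-en-2-olate | [Na+].[O-][C@@H](Cc1cc(OC)cc(C)c1OC)C(C)=C | intermediate
12 | 1-[(2S)-3-methyl-2-{[(2E,6E)-3,7,11-trimethyldodeca-2,6,10-trien-1-yl]oxy}but-3-en-1-yl]-2,5-dimethoxy-3-methylbenzene | CC(C)=CCC/C(C)=C/CC/C(C)=C/CO[C@@H](Cc1cc(OC)cc(C)c1OC)C(C)=C | intermediate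
13 | α-lithio derivative of 12 (lithium on C5', the O–CH carbon of the farnesyl unit) | CC(C)=CCC/C(C)=C/CC/C(C)=C/C([Li])O[C@@H](Cc1cc(OC)cc(C)c1OC)C(C)=C | intermediate
14 | (2E,5R,6E,10E)-1-(2,5-dimethoxy-3-methylphenyl)-3,7,11,15-tetramethylhexadeca-2,6,10,14-tetraen-5-ol | CC(C)=CCC/C(C)=C/CC/C(C)=C/[C@H](O)C/C(C)=C/Cc1cc(OC)cc(C)c1OC | intermediate
15 | 2-[(2E,5R,6E,10E)-5-hydroxy-3,7,11,15-tetramethylhexadeca-2,6,10,14-tetraen-1-yl]-6-methylcyclohexa-2,5-diene-1,4-dione | CC(C)=CCC/C(C)=C/CC/C(C)=C/[C@H](O)C/C(C)=C/CC1=CC(=O)C=C(C)C1=O | intermediate
16 | 2-[(2E,5R,6E,10E)-5-hydroxy-3,7,11,15-tetramethylhexadeca-2,6,10,14-tetraen-1-yl]-6-methylbenzene-1,4-diol | CC(C)=CCC/C(C)=C/CC/C(C)=C/[C@H](O)C/C(C)=C/Cc1cc(O)cc(C)c1O | target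

## Step count and risk

Total step count: 9. Longest linear sequence: 9 steps (from 1 to 16); the C15 unit 10 and the C5 unit 4 are bought.

Step 8 (key step). Three things may go wrong.
- Lithiation may occur at the wrong site (C2'–H or the benzylic C1'), or the anion may take the [1,2] path on warming.
- The transition state may be less ordered than assumed, which would show as Z olefin at C2'=C3' or as erosion of the chirality transfer to C5'.
- The allyl anion may equilibrate and lose the 6'E geometry.

The fallback abandons the sigmatropic step and makes the C4'–C5' bond by carbonyl addition; it sets out from 6 and comes back at 14. Alcohol 6 is converted (MsCl, LiCl, 2,4,6-collidine, DMF, 0 °C) into 1-[(2E)-4-chloro-3-methylbut-2-en-1-yl]-2,5-dimethoxy-3-methylbenzene F1. F1 is metalated with activated barium (from BaI2 and lithium biphenylide, THF, −78 °C) to the allylbarium chloride F2, which is known to add to aldehydes at its α-carbon with retention of olefin geometry. Addition of F2 to (2E,6E)-farnesal F3 gives the racemic linear alcohol F4. Buffered Dess–Martin oxidation gives the dienone F5. Corey–Bakshi–Shibata reduction with the (S)-2-methyl-oxazaborolidine and catecholborane (toluene, −78 °C), with the alkenyl group as the large substituent, should give (R)-configured 14. The last two operations also repair 14 of insufficient enantiomeric purity from step 8.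

Step 3. The SN2' opening may give too much Z isomer, or some direct SN2 opening at the oxirane CH2. A Z impurity would be epoxidised to the opposite C2' configuration in step 4. The fallback separates C–C bond formation from oxygenation; it sets out from 5 and comes back at 6. 5 is coupled (CuI cat., THF, 0 °C) with 1-bromo-3-methylbut-2-ene F6 to give the prenyl arene 2,5-dimethoxy-1-methyl-3-(3-methylbut-2-en-1-yl)benzene F7. Allylic oxidation of F7 with SeO2 (cat.) and t-BuOOH in CH2Cl2 should be selective for the (E)-methyl group and give 6; any over-oxidised enal is reduced back with NaBH4.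

Step 6 (with step 5). Iodide formation next to the fully substituted epoxide carbon may be slow, and the epoxy iodide may be opened by iodide before zinc is added. The fallback replaces steps 5 and 6 by a Wharton transposition; it sets out from 7 and comes back at 9. 7 is oxidised (SO3·pyridine, DMSO, iPr2NEt, 0 °C) to the epoxy aldehyde (2R,3S)-3-(2,5-dimethoxy-3-methylbenzyl)-2-methyloxirane-2-carbaldehyde F8. Treatment of F8 with N2H4·H2O and catalytic AcOH in MeOH at 0 °C gives 9 with loss of dinitrogen; the C2'–O bond is again untouched.

Step 9. The tetravalent cerium salt may also oxidise the free C5' allylic alcohol, or the nitric acid set free may ionise it; the quinone may cyclise onto the side chain before reduction. The fallback masks the alcohol during the oxidation; it sets out from 14 and comes back at 16. 14 is acetylated (Ac2O, pyridine, DMAP) to the acetate F9, which is oxidised under the same conditions to the quinone acetate F10. Dithionite reduction gives the hydroquinone acetate F11, and degassed K2CO3 in MeOH at 0 °C under argon removes the acetate to give 16.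

## Further compounds

F1 | step 8 | 1-[(2E)-4-chloro-3-methylbut-2-en-1-yl]-2,5-dimethoxy-3-methylbenzene | ClC/C(C)=C/Cc1cc(OC)cc(C)c1OC
F2 | step 8 | [(2E)-4-(2,5-dimethoxy-3-methylphenyl)-2-methylbut-2-en-1-yl]barium chloride | Cl[Ba]C/C(C)=C/Cc1cc(OC)cc(C)c1OC
F3 | step 8 | (2E,6E)-3,7,11-trimethyldodeca-2,6,10-trienal (farnesal) | CC(C)=CCC/C(C)=C/CC/C(C)=C/C=O
F4 | step 8 | racemic (2E,6E,10E)-1-(2,5-dimethoxy-3-methylphenyl)-3,7,11,15-tetramethylhexadeca-2,6,10,14-tetraen-5-ol | CC(C)=CCC/C(C)=C/CC/C(C)=C/C(O)C/C(C)=C/Cc1cc(OC)cc(C)c1OC
F5 | step 8 | (2E,6E,10E)-1-(2,5-dimethoxy-3-methylphenyl)-3,7,11,15-tetramethylhexadeca-2,6,10,14-tetraen-5-one | CC(C)=CCC/C(C)=C/CC/C(C)=C/C(=O)C/C(C)=C/Cc1cc(OC)cc(C)c1OC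
F6 | step 3 | 1-bromo-3-methylbut-2-ene | CC(C)=CCBr
F7 | step 3 | 2,5-dimethoxy-1-methyl-3-(3-methylbut-2-en-1-yl)benzene | CC(C)=CCc1cc(OC)cc(C)c1OC
F8 | step 6 | (2R,3S)-3-(2,5-dimethoxy-3-methylbenzyl)-2-methyloxirane-2-carbaldehyde | O=C[C@]1(C)O[C@H]1Cc2cc(OC)cc(C)c2OC
F9 | step 9 | (2E,5R,6E,10E)-1-(2,5-dimethoxy-3-methylphenyl)-3,7,11,15-tetramethylhexadeca-2,6,10,14-tetraen-5-yl acetate | CC(C)=CCC/C(C)=C/CC/C(C)=C/[C@H](OC(C)=O)C/C(C)=C/Cc1cc(OC)cc(C)c1OC
F10 | step 9 | (2E,5R,6E,10E)-3,7,11,15-tetramethyl-1-(5-methyl-3,6-dioxocyclohexa-1,4-dien-1-yl)hexadeca-2,6,10,14-tetraen-5-yl acetate | CC(C)=CCC/C(C)=C/CC/C(C)=C/[C@H](OC(C)=O)C/C(C)=C/CC1=CC(=O)C=C(C)C1=O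
F11 | step 9 | (2E,5R,6E,10E)-1-(2,5-dihydroxy-3-methylphenyl)-3,7,11,15-tetramethylhexadeca-2,6,10,14-tetraen-5-yl acetate | CC(C)=CCC/C(C)=C/CC/C(C)=C/[C@H](OC(C)=O)C/C(C)=C/Cc1cc(O)cc(C)c1O
A1 | alternative 1 | (3E)-5-(2,5-dimethoxy-3-methylphenyl)-3-methylpent-3-enal | O=CC/C(C)=C/Cc1cc(OC)cc(C)c1OC
A2 | alternative 1 | (1E,5E)-1-iodo-2,6,10-trimethylundeca-1,5,9-triene | CC(C)=CCC/C(C)=C/CC/C(C)=C/I
A3 | alternative 2 | (2E,5R,6E,10E)-1-bromo-5-[(tert-butyldimethylsilyl)oxy]-3,7,11,15-tetramethylhexadeca-2,6,10,14-tetraene | CC(C)=CCC/C(C)=C/CC/C(C)=C/[C@H](O[Si](C)(C)C(C)(C)C)C/C(C)=C/CBr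
A4 | alternative 3 | 2-methyl-6-[(2E,6E,10E)-3,7,11,15-tetramethylhexadeca-2,6,10,14-tetraen-1-yl]benzene-1,4-diol | CC(C)=CCC/C(C)=C/CC/C(C)=C/CC/C(C)=C/Cc1cc(O)cc(C)c1O
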